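**Retrosynthetic overview**

1. Endgame: the target comes from ketol 17 (C1–OH, C9=O). An Evans–Tishchenko reduction with 3-methylbut-2-enal makes the C1 senecioate and the 9β-carbinol (1,9-anti) in one step; the C2/C9 acetates and the free O14 follow.
2. Ring A (C1–C2–C3=C4–C5–C10) is cut at three bonds: C3=C4 (ring-closing metathesis), C10–C1 (aldol) and C5–C4 (conjugate addition). C3, C4 and C15 are then a second isopropenyl group, so ring B is a latent trans-3,5-di(isopropenyl)cyclohexanone: one isopropenyl group stays as C11–C13, the other is consumed.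
3. Key disconnection: enone 9 + isopropenyl nucleophile + (S)-2-(triethylsilyloxy)but-3-enal 13 in one flask, which sets C5, the quaternary C10 and C1.
4. Enone 9 comes from cyclohex-2-enone by Rh-catalysed asymmetric isopropenyl addition (C7), desaturation and Morita–Baylis–Hillman hydroxymethylation (C14); aldehyde 13 comes from (S)-but-3-ene-1,2-diol (C2).
5. Order of rings: ring B is the starting cyclohexenone; ring A is closed by metathesis in step 8.

Key step: step 7

Remark: eudesmane numbering is used (decalin C1–C10, C14 = CH2O on C10, C15 = CH3 on C4, C11–C13 = isopropenyl on C7); the target is 1R,2S,5R,7S,9S,10S, a trans-decalin with O1, O2 and C14 on one face and H5, O9 and the C7 isopropenyl group on the other.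

**Route**

Step 1
Reactants: 1 cyclohex-2-en-1-one; 2 potassium trifluoro(prop-1-en-2-yl)borate
Product: 3 (S)-3-(prop-1-en-2-yl)cyclohexan-1-one
Conditions: [Rh(cod)2]BF4 (3 mol %), (S)-BINAP (3.3 mol %), toluene/H2O 10:1, 105 °C
Reagents that add atoms: potassium trifluoro(prop-1-en-2-yl)borate (2), C=C(C)[B-](F)(F)F.[K+]
Why: Rhodium-catalysed asymmetric 1,4-addition of an alkenylboron reagent (Hayashi–Miyaura type) in which the (S)-BINAP–rhodium alkenyl species should add to one face of the enone and set the future C7 as S, in line with the usual sense of induction for cyclohexenone.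

Step 2
Reactants: 3 (S)-3-(prop-1-en-2-yl)cyclohexan-1-one
Product: 5 (S)-5-(prop-1-en-2-yl)cyclohex-2-en-1-one, via silyl enol ether 4 (not isolated)
Conditions: LDA, TMSCl, THF, −78 °C; then Pd(OAc)2 (10 mol %), O2 (1 atm), DMSO, 25 °C
Reagents that add atoms: none
Why: Kinetic deprotonation with the bulky amide should take the α-proton on the side remote from the branched C3 substituent, and Saegusa–Ito oxidation of silyl enol ether 4 then places the double bond on that side without touching the stereocenter.

Step 3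
Reactants: 5 (S)-5-(prop-1-en-2-yl)cyclohex-2-en-1-one; 6 formaldehyde
Product: 7 (S)-2-(hydroxymethyl)-5-(prop-1-en-2-yl)cyclohex-2-en-1-one
Conditions: 37% aq. HCHO, DMAP (20 mol %), THF, 25 °C
Reagents that add atoms: formaldehyde (6), C=O
Why: Morita–Baylis–Hillman hydroxymethylation of a cyclic enone, which puts C14 at the alcohol oxidation level on the future C10 and creates no stereocenter.

Step 4
Reactants: 7 (S)-2-(hydroxymethyl)-5-(prop-1-en-2-yl)cyclohex-2-en-1-one; 8 tert-butyl(chloro)diphenylsilane
Product: 9 (S)-2-{[(tert-butyldiphenylsilyl)oxy]methyl}-5-(prop-1-en-2-yl)cyclohex-2-en-1-one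
Conditions: TBDPSCl, imidazole, CH2Cl2, 0 → 25 °C
Reagents that add atoms: tert-butyl(chloro)diphenylsilane (8), CC(C)(C)[Si](Cl)(c1ccccc1)c1ccccc1
Why: Standard silylation of a primary allylic alcohol, chosen because the non-chelating TBDPS ether is a poor leaving group for β-elimination from the enolate of step 7 and lasts to the final step.

Step 5
Reactants: 10 (S)-but-3-ene-1,2-diol; 11 chlorotriethylsilane
Product: 12 (S)-3,4-bis(triethylsilyloxy)but-1-ene
Conditions: TESCl (2.3 equiv), imidazole, DMAP (cat.), CH2Cl2, 0 °C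
Reagents that add atoms: chlorotriethylsilane (11), CC[Si](Cl)(CC)CC
Why: Standard silylation of both hydroxyls of the chiral-pool diol, which leaves the future C2 stereocenter untouched.

Step 6
Reactants: 12 (S)-3,4-bis(triethylsilyloxy)but-1-ene
Product: 13 (S)-2-(triethylsilyloxy)but-3-enal
Conditions: (COCl)2, DMSO, CH2Cl2, −78 → −30 °C; then i-Pr2NEt, −78 °C; crude aldehyde used at once
Reagents that add atoms: none
Why: Under Swern conditions a primary triethylsilyl ether is cleaved and oxidised in one operation while the secondary one stays, a known chemoselective oxidative desilylation that gives the α-silyloxy aldehyde without a separate deprotection and, when kept cold and used crude, without epimerisation or conjugation of the double bond.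

Step 7
Reactants: 9 (S)-2-{[(tert-butyldiphenylsilyl)oxy]methyl}-5-(prop-1-en-2-yl)cyclohex-2-en-1-one; 14 isopropenylmagnesium bromide; 13 (S)-2-(triethylsilyloxy)but-3-enal
Product: 16 (2R,3R,5S)-2-{[(tert-butyldiphenylsilyl)oxy]methyl}-2-[(1R,2S)-1-hydroxy-2-(triethylsilyloxy)but-3-en-1-yl]-3,5-di(prop-1-en-2-yl)cyclohexan-1-one, via magnesium enolate 15 (not isolated)
Conditions: 14 (1.3 equiv), CuBr·SMe2 (10 mol %), THF, −78 → −40 °C; then 13 (1.5 equiv), −78 °C; sat. aq. NH4Cl at −78 °C
Reagents that add atoms: isopropenylmagnesium bromide (14), C=C(C)[Mg]Br; (S)-2-(triethylsilyloxy)but-3-enal (13), O=C[C@@H](O[Si](CC)(CC)CC)C=C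
Why: Copper-catalysed conjugate addition of the isopropenyl Grignard reagent to enone 9 gives the regiodefined tetrasubstituted magnesium enolate 15, which is trapped in the same flask by aldol addition to aldehyde 13; the closest known reaction type is the cuprate addition–aldol three-component coupling of carvone and other 2-substituted cyclohexenones. The step closes no ring: it forms the C4–C5 and C1–C10 bonds and so brings in every carbon of ring A, which step 8 then closes. C5 is set by axial attack of the copper reagent anti to the C7 isopropenyl group (3,5-trans), and the quaternary C10 by attack of the aldehyde on the enolate face anti to the new, pseudoaxial C5 isopropenyl group (2,3-trans), which leaves C14 cis and C1 trans to C4 as the trans-decalin needs. C1 is set by a Zimmerman–Traxler chair of the ring-constrained (E)-type enolate, which places the new hydroxyl syn to the CH2OSi group, and the same aldehyde face is the Felkin–Anh face of (S)-13 (attack anti to the silyloxy group, 1,2-anti diol), so enolate control and aldehyde control are matched. The step needs facial selectivity at three centres and addition rather than proton transfer; the two trans-directing ring substituents, the non-chelating silyl ethers and the low temperature, which holds back β-silanolate elimination, retro-aldol cleavage and enolisation of 13, should secure this. Any minor enantiomer of 9 ends up in a diastereomer of 16 and is removed at this stage.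

Step 8
Reactants: 16 (2R,3R,5S)-2-{[(tert-butyldiphenylsilyl)oxy]methyl}-2-[(1R,2S)-1-hydroxy-2-(triethylsilyloxy)but-3-en-1-yl]-3,5-di(prop-1-en-2-yl)cyclohexan-1-one
Product: 17 (1R,2S,5R,7S,10R)-14-[(tert-butyldiphenylsilyl)oxy]-1-hydroxy-2-(triethylsilyloxy)eudesma-3,11-dien-9-one
Conditions: Hoveyda–Grubbs II catalyst (5 mol %), toluene (5 mM), 80 °C
Reagents that add atoms: none
Why: Ring-closing metathesis between the vinyl group on C2 and the isopropenyl group on C5 closes ring A as a cyclohexene with the trisubstituted C3=C4 bond, whereas the isopropenyl group on C7 could only give a bridged ring and stays; no stereocenter is touched.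

Step 9
Reactants: 17 (1R,2S,5R,7S,10R)-14-[(tert-butyldiphenylsilyl)oxy]-1-hydroxy-2-(triethylsilyloxy)eudesma-3,11-dien-9-one; 18 3-methylbut-2-enal
Product: 19 (1R,2S,5R,7S,9S,10S)-14-[(tert-butyldiphenylsilyl)oxy]-9-hydroxy-2-(triethylsilyloxy)eudesma-3,11-dien-1-yl 3-methylbut-2-enoate
Conditions: SmI2 (30 mol %), 18 (6 equiv), THF, −10 °C
Reagents that add atoms: 3-methylbut-2-enal (18), CC(C)=CC=O
Why: Evans–Tishchenko reduction, in which the samarium-bound hemiacetal formed from the C1 hydroxyl and the enal delivers its hydride inside a six-membered chelate to the α face of the C9 ketone, so that the 1,9-anti diol forms with C9 as S (9β-OH) and the C1 oxygen is left as the 3-methylbut-2-enoate.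

Step 10
Reactants: 19 (1R,2S,5R,7S,9S,10S)-14-[(tert-butyldiphenylsilyl)oxy]-9-hydroxy-2-(triethylsilyloxy)eudesma-3,11-dien-1-yl 3-methylbut-2-enoate; 20 acetic anhydride
Product: 22 (1R,2S,5R,7S,9S,10S)-2,9-diacetoxy-14-[(tert-butyldiphenylsilyl)oxy]eudesma-3,11-dien-1-yl 3-methylbut-2-enoate, via diol 21 (not isolated)
Conditions: PPTS (0.2 equiv), MeOH, 0 → 25 °C; concentrate; then Ac2O, DMAP, pyridine, 0 → 40 °C
Reagents that add atoms: acetic anhydride (20), CC(=O)OC(C)=O
Why: Mild acidic methanolysis removes the secondary triethylsilyl ether in the presence of the primary TBDPS ether and the ester, and DMAP-catalysed acetylation of the crude diol first caps the allylic C2 hydroxyl before the neighbouring ester can migrate and then, on warming, the hindered axial C9 hydroxyl.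

Step 11
Reactants: 22 (1R,2S,5R,7S,9S,10S)-2,9-diacetoxy-14-[(tert-butyldiphenylsilyl)oxy]eudesma-3,11-dien-1-yl 3-methylbut-2-enoate
Product: 23 (1R,2S,5R,7S,9S,10S)-2,9-diacetoxy-14-hydroxyeudesma-3,11-dien-1-yl 3-methylbut-2-enoate (CNP0320218.1)
Conditions: HF·pyridine, pyridine, THF, 0 → 25 °C
Reagents that add atoms: none
Why: Fluoride-mediated desilylation under buffered, weakly acidic conditions frees the C14 hydroxyl without ester cleavage and without acyl migration from O1 to O14.

**Compound list**

1 | cyclohex-2-en-1-one | O=C1C=CCCC1 | starting material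
2 | potassium trifluoro(prop-1-en-2-yl)borate | C=C(C)[B-](F)(F)F.[K+] | starting material
3 | (S)-3-(prop-1-en-2-yl)cyclohexan-1-one | C=C(C)[C@H]1CCCC(=O)C1 | intermediate
4 | (S)-trimethyl{[5-(prop-1-en-2-yl)cyclohex-1-en-1-yl]oxy}silane | C=C(C)[C@H]1CCC=C(O[Si](C)(C)C)C1 | intermediate
5 | (S)-5-(prop-1-en-2-yl)cyclohex-2-en-1-one | C=C(C)[C@H]1CC=CC(=O)C1 | intermediate
6 | formaldehyde | C=O | starting material
7 | (S)-2-(hydroxymethyl)-5-(prop-1-en-2-yl)cyclohex-2-en-1-one | C=C(C)[C@H]1CC=C(CO)C(=O)C1 | intermediate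
8 | tert-butyl(chloro)diphenylsilane | CC(C)(C)[Si](Cl)(c1ccccc1)c1ccccc1 | starting material
9 | (S)-2-{[(tert-butyldiphenylsilyl)oxy]methyl}-5-(prop-1-en-2-yl)cyclohex-2-en-1-one | C=C(C)[C@H]1CC=C(CO[Si](c2ccccc2)(c2ccccc2)C(C)(C)C)C(=O)C1 | intermediate
10 | (S)-but-3-ene-1,2-diol | OC[C@@H](O)C=C | starting material
11 | chlorotriethylsilane | CC[Si](Cl)(CC)CC | starting material
12 | (S)-3,4-bis(triethylsilyloxy)but-1-ene | CC[Si](CC)(CC)OC[C@@H](O[Si](CC)(CC)CC)C=C | intermediate
13 | (S)-2-(triethylsilyloxy)but-3-enal | O=C[C@@H](O[Si](CC)(CC)CC)C=C | intermediate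
14 | isopropenylmagnesium bromide | C=C(C)[Mg]Br | starting material
15 | bromomagnesium (3R,5S)-2-{[(tert-butyldiphenylsilyl)oxy]methyl}-3,5-di(prop-1-en-2-yl)cyclohex-1-en-1-olate | C=C(C)[C@@H]1CC(O[Mg]Br)=C(CO[Si](c2ccccc2)(c2ccccc2)C(C)(C)C)[C@H](C1)C(C)=C | intermediate
16 | (2R,3R,5S)-2-{[(tert-butyldiphenylsilyl)oxy]methyl}-2-[(1R,2S)-1-hydroxy-2-(triethylsilyloxy)but-3-en-1-yl]-3,5-di(prop-1-en-2-yl)cyclohexan-1-one | C=C(C)[C@@H]1CC(=O)[C@](CO[Si](c2ccccc2)(c2ccccc2)C(C)(C)C)([C@@H](O)[C@@H](O[Si](CC)(CC)CC)C=C)[C@H](C1)C(C)=C | intermediate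
17 | (1R,2S,5R,7S,10R)-14-[(tert-butyldiphenylsilyl)oxy]-1-hydroxy-2-(triethylsilyloxy)eudesma-3,11-dien-9-one | C=C(C)[C@@H]1CC(=O)[C@@]2(CO[Si](c3ccccc3)(c3ccccc3)C(C)(C)C)[C@H](C1)C(C)=C[C@H](O[Si](CC)(CC)CC)[C@@H]2O | intermediate
18 | 3-methylbut-2-enal | CC(C)=CC=O | starting material
19 | (1R,2S,5R,7S,9S,10S)-14-[(tert-butyldiphenylsilyl)oxy]-9-hydroxy-2-(triethylsilyloxy)eudesma-3,11-dien-1-yl 3-methylbut-2-enoate | C=C(C)[C@@H]1C[C@H](O)[C@@]2(CO[Si](c3ccccc3)(c3ccccc3)C(C)(C)C)[C@H](C1)C(C)=C[C@H](O[Si](CC)(CC)CC)[C@@H]2OC(=O)C=C(C)C | intermediate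
20 | acetic anhydride | CC(=O)OC(C)=O | starting material
21 | (1R,2S,5R,7S,9S,10S)-14-[(tert-butyldiphenylsilyl)oxy]-2,9-dihydroxyeudesma-3,11-dien-1-yl 3-methylbut-2-enoate | C=C(C)[C@@H]1C[C@H](O)[C@@]2(CO[Si](c3ccccc3)(c3ccccc3)C(C)(C)C)[C@H](C1)C(C)=C[C@H](O)[C@@H]2OC(=O)C=C(C)C | intermediate
22 | (1R,2S,5R,7S,9S,10S)-2,9-diacetoxy-14-[(tert-butyldiphenylsilyl)oxy]eudesma-3,11-dien-1-yl 3-methylbut-2-enoate | C=C(C)[C@@H]1C[C@H](OC(C)=O)[C@@]2(CO[Si](c3ccccc3)(c3ccccc3)C(C)(C)C)[C@H](C1)C(C)=C[C@H](OC(C)=O)[C@@H]2OC(=O)C=C(C)C | intermediate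
23 | (1R,2S,5R,7S,9S,10S)-2,9-diacetoxy-14-hydroxyeudesma-3,11-dien-1-yl 3-methylbut-2-enoate (CNP0320218.1) | C=C(C)[C@@H]1C[C@H](OC(C)=O)[C@@]2(CO)[C@H](C1)C(C)=C[C@H](OC(C)=O)[C@@H]2OC(=O)C=C(C)C | target

**Step count and risks**

Total step count: 11. Longest linear sequence: 9 (steps 1–4 and 7–11); steps 5–6 make aldehyde 13 in a side branch.

The three steps most likely to fail:

1. The key step (step 7). What may go wrong: proton transfer from the enolisable aldehyde 13 to enolate 15, β-elimination of silanolate from 15 on warming, or loss of facial control in the closed aldol transition state. The fallback sets out from 9. The conjugate addition is run with chlorotrimethylsilane as trap (isopropenylmagnesium bromide, CuBr·SMe2, TMSCl, THF, −78 °C) to give the isolable silyl enol ether {[(3R,5S)-2-{[(tert-butyldiphenylsilyl)oxy]methyl}-3,5-di(prop-1-en-2-yl)cyclohex-1-en-1-yl]oxy}trimethylsilane F1. F1 is then joined to 13 in a Mukaiyama aldol addition (BF3·OEt2, CH2Cl2, −78 °C). The open transition state has no basic enolate and leaves C1 to Felkin–Anh control by the silyloxy group of 13, while C10 is still set anti to the C5 isopropenyl group. The fallback comes back to the route at 16.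

2. The Evans–Tishchenko step (step 9). What may go wrong: retro-aldol cleavage of the hindered ketol under the Lewis-acidic conditions, or consumption of the enal by samarium without hydride transfer. The fallback sets out from 17. Hydroxyl-directed reduction with Me4NBH(OAc)3 (AcOH/MeCN, −30 °C; intramolecular hydride delivery, 1,3-anti) should give (1R,2S,5R,7S,9S,10S)-14-[(tert-butyldiphenylsilyl)oxy]-2-(triethylsilyloxy)eudesma-3,11-diene-1,9-diol F2. The equatorial C1 hydroxyl of F2 is then esterified in preference to the axial C9 hydroxyl, which is shielded by the syn-axial isopropenyl group. This uses 3-methylbut-2-enoic acid under Yamaguchi conditions (2,4,6-trichlorobenzoyl chloride, Et3N, DMAP, toluene, 0 °C). The fallback comes back to the route at 19.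

3. The desaturation (step 2). What may go wrong: poor regioselectivity of the kinetic enolisation, so that part of the material is desaturated toward the isopropenyl-bearing carbon. The fallback sets out from 3. Claisen formylation under equilibrating conditions (HCO2Et, NaOMe, Et2O, 0 → 25 °C) goes to the less hindered α-carbon and gives (S,Z)-2-(hydroxymethylene)-5-(prop-1-en-2-yl)cyclohexan-1-one F3. Selenenylation (PhSeCl, pyridine, CH2Cl2, 0 °C) gives (4S)-2-oxo-1-(phenylselanyl)-4-(prop-1-en-2-yl)cyclohexane-1-carbaldehyde F4. Deformylation (K2CO3, MeOH) gives (5S)-2-(phenylselanyl)-5-(prop-1-en-2-yl)cyclohexan-1-one F5. Oxidation (H2O2, CH2Cl2, 0 °C) brings about selenoxide syn-elimination, which can only go toward the ring CH2. The fallback comes back to the route at 5.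

**Further compounds**

F1 | step 7 | {[(3R,5S)-2-{[(tert-butyldiphenylsilyl)oxy]methyl}-3,5-di(prop-1-en-2-yl)cyclohex-1-en-1-yl]oxy}trimethylsilane | C=C(C)[C@@H]1CC(O[Si](C)(C)C)=C(CO[Si](c2ccccc2)(c2ccccc2)C(C)(C)C)[C@H](C1)C(C)=C
F2 | step 9 | (1R,2S,5R,7S,9S,10S)-14-[(tert-butyldiphenylsilyl)oxy]-2-(triethylsilyloxy)eudesma-3,11-diene-1,9-diol | C=C(C)[C@@H]1C[C@H](O)[C@@]2(CO[Si](c3ccccc3)(c3ccccc3)C(C)(C)C)[C@H](C1)C(C)=C[C@H](O[Si](CC)(CC)CC)[C@@H]2O
F3 | step 2 | (S,Z)-2-(hydroxymethylene)-5-(prop-1-en-2-yl)cyclohexan-1-one | C=C(C)[C@H]1CC/C(=C/O)C(=O)C1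
F4 | step 2 | (4S)-2-oxo-1-(phenylselanyl)-4-(prop-1-en-2-yl)cyclohexane-1-carbaldehyde (both epimers at C1) | C=C(C)[C@H]1CCC(C=O)([Se]c2ccccc2)C(=O)C1
F5 | step 2 | (5S)-2-(phenylselanyl)-5-(prop-1-en-2-yl)cyclohexan-1-one (both epimers at C2) | C=C(C)[C@H]1CCC([Se]c2ccccc2)C(=O)C1
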